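The data are calculated with made-up constants; the scatter is artificial.

If substrate is fed slowly into a flask, what matters for side product B is how much substrate stands in the flask at any moment, so we reckon that level first.

| flask | substrate | coupling partner | protic impurity | remark | time |
|---|---|---|---|---|---|
| south-west | 10 mM | 1.05 equiv | 5 mM | run made earlier |  |
| north | 14 mM | 1.05 equiv | 5 mM | run made earlier |  |
| south | 22 mM | 1.05 equiv | 5 mM | run made earlier |  |
| Monday's | 10 mM | 1.05 equiv | 5.00 mM | everything together at the start | 1.0 h |
| Friday's | 10 mM (fed, over 40 min) | 1.05 equiv | 5.00 mM | all else is in the flask from the start; the feed brings no volume worth counting | 1.0 h |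
| Sunday's | 10 mM | 1.05 equiv (fed, over 4.0 min) | 5.00 mM | all else is in the flask from the start; the feed brings no volume worth counting | 1.0 h |
| Thursday's | 10 mM | 1.05 equiv (fed, over 40 min) | 5.00 mM | all else is in the flask from the start; the feed brings no volume worth counting | 1.0 h |

- south-west (time / min: side product A / %, target / %, substrate / %): 5.00: 56.8, 18.5, 11.2; 8.00: 63.1, 18.0, 3.8; 12.0: 65.2, 17.5, 1.6; 20.0: 66.7, 16.4, 1.0; 40.0: 71.2, 12.5, 1.3; 60.0: 74.2, 10.3, 0.7
- north (time / min: side product A / %, target / %, substrate / %): 4.00: 48.9, 20.9, 13.3; 6.00: 52.7, 22.6, 6.6; 10.0: 57.6, 22.3, 0.7; 20.0: 60.0, 20.5, 0.5; 30.0: 62.9, 18.3, 0.9; 50.0: 65.3, 15.8, 0.6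
- south (time / min: side product A / %, target / %, substrate / %): 8.00: 46.1, 29.8, 2.1; 15.0: 48.8, 28.4, 0.6; 25.0: 49.9, 24.8, 1.1; 30.0: 52.3, 24.1, 0.4; 40.0: 54.8, 22.4, 0; 50.0: 55.3, 20.3, 1.9

(each reading ± 0.5 percentage points)

- the flask with the highest amount of side product A, in percent of the substrate charged ("all alike" if they lie within 1.5 percentage points) (Monday's / Friday's / Sunday's / Thursday's / all alike)
- final side product A, as a percentage of the substrate charged, in Monday's
- final side product A, as a percentage of the substrate charged, in Friday's
- final side product A, as a percentage of the substrate charged, in Sunday's
- final side product A, as a percentage of the substrate charged, in Thursday's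

- percent here means substrate units held: one side product B counts as two
- reactions considered so far: substrate + coupling partner <-> target; 2 substrate -> side product B; coupling partner + protic impurity -> quenched reagent; substrate -> side product A

We start from the south-west run, in which Monday's recipe was already made. Monday's should therefore end near that run's last reading, 74.2% of side product A. Between its first two readings the substrate falls from 11.2% to 3.8%, a pseudo-first-order loss of 0.360 min⁻¹. In Friday's, substrate enters at 0.250 mM min⁻¹, and it piles up until loss equals feed. We call the feed rate divided by the loss the standing level, 0.694 mM.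

Side product B needs two substrates to meet, so its share should follow the substrate level. By difference, the south-west run held 14.8% as side product B at its last reading, and in that run we take the average substrate unit to have met about 5.00 mM on its way out. Scaling to the standing level gives Friday's 2.05%. Taking the south-west run's last target and substrate readings for the rest leaves 86.9% of side product A.

The weak link is that borrowed target reading, since Friday's substrate enters on average 40.0 min before the end, less than the south-west run's 60.0 min. Using the reading at 40.0 min instead, 12.5%, we commit to 84.7%. Monday's, Sunday's and Thursday's start with the whole substrate charge in the flask, 10 mM, far above Friday's standing level, so we expect less side product B in Friday's than in them, and on that ground we name Friday's as the flask with the most side product A.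

The forecast named Friday's as the flask with the most side product A, with 74% for Monday's, 85% for Friday's, 76% for Sunday's and 80% for Thursday's, saying of Thursday's that “the impurity eats the fed partner”.

    substrate + coupling partner ⇌ target (K = 920 L mol⁻¹, k = 0.210 L mol⁻¹ s⁻¹)
    2 substrate → side product B (k = 0.130 L mol⁻¹ s⁻¹)
    coupling partner + protic impurity → quenched reagent (k = 0.450 L mol⁻¹ s⁻¹)
    substrate → side product A (k = 0.00510 s⁻¹)

Friday's ends at 86.0% of side product A, against 74.0% in Monday's, 76.1% in Sunday's and 80.1% in Thursday's. Over the first 40 min, Friday's held on average 0.634 mM of substrate, close to the standing level. With 6.0 mM of substrate in Friday's recipe and the same loss taken, the standing level drops to 0.416 mM, and scaling Friday's final 2.73% of side product B by that level gives 1.64%. That neighbouring flask ends with 1.96% of side product B.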